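What is left of the coupling partner after the starting material has taken its one equivalent is the quantity I would examine here; call it the surplus.

the same everywhere: starting material 0.10 M

| flask | fresh partner | coupling partner | remark | time |
|---|---|---|---|---|
| south | 0.90 equiv | 1.1 equiv | run made earlier |  |
| east | 0.90 equiv | 4.8 equiv | run made earlier |  |
| dawn | 0.900 equiv | 2.00 equiv |  | 4.0 min |
| dusk | 0.900 equiv | 6.00 equiv |  | 1.2 min |

| run | time / min | target / % |
|---|---|---|
| south | 0.500 | 6 |
| south | 1.33 | 10 |
| south | 2.50 | 6 |
| south | 4.00 | 7 |
| east | 0.333 | 18 |
| east | 0.667 | 36 |
| east | 1.50 | 45 |
| east | 4.00 | 49 |

(readings scatter by 2 percentage points)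

- the winner by amount of target, in percent of the starting material charged; "neither" if no more than 2 percentage points parts them (dawn / dusk / neither)
- how much target is there at the end, in percent of the starting material charged: dawn
- how much target is there at the end, in percent of the starting material charged: dusk

Why the surplus? The target is built from the open intermediate and the second intermediate, and each of them costs coupling partner. I therefore book one equivalent for the starting material and let the rest feed the second intermediate. South then holds a surplus of 0.100 equiv and east 3.80 equiv. By this booking the coupling partner is the limiting reagent for the second intermediate in south, its surplus being smaller than the 0.90 equiv of fresh partner.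

What does one equivalent of surplus yield? South's last reading gives 0.700 equiv⁻¹. Dawn has a surplus of 1.00 equiv, so my first answer for dawn is 70.0 %.

Does that survive? Put it against east, which gives 0.129 equiv⁻¹, less than south. The yield per equivalent read from east is the lower of the two, so I go round again with a saturating curve: target equals ceiling times surplus over surplus plus knee. Through the last readings of south and east the knee comes to 0.735 equiv. The knee is the surplus at which target stands at half the ceiling, and the ceiling comes to 58.5 %. Dawn then comes to 33.7 %, and dusk's plateau to 51.0 %.

Where is the weak spot? South's reading carries 2 percentage points of scatter on 7 %, so the knee is soft.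

And the clock? Dawn stops at the time of east's last reading, so I read it as a plateau. Dusk stops at 1.2 min, when east, interpolated between its readings, stood at 85.2 % of its last reading. Taking that share for dusk, I reckon 43.4 %.

The forecast also names dusk as winner, but with 17 % for dawn and 48 % for dusk: "Interpolating, and allowing for partner decomposition, gives about 17%".

The flasks give dusk as winner, with 36.4 % for dawn and 42.6 % for dusk.

    2 second intermediate → homo product (k = 0.0986 M⁻¹ s⁻¹)
    starting material + coupling partner → open intermediate (k = 5.97 M⁻¹ s⁻¹)
    coupling partner → decomposed reagent (k = 0.00879 s⁻¹)
    coupling partner + fresh partner → second intermediate (k = 0.279 M⁻¹ s⁻¹)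
    open intermediate + second intermediate → target (k = 0.290 M⁻¹ s⁻¹)
    second intermediate → side product (k = 0.0137 s⁻¹)

The curve stood 2.7 points below dawn's result and 0.80 points above dusk's. A neighbouring flask is charged like dusk but with 2.40 equiv of coupling partner, and it stops at the same time. Its surplus of 1.40 equiv, set against the same knee, gives a plateau of 38.3 %, and the same share of east's course brings that to 32.6 %. That neighbour holds 31.7 % of target, with 13 % of its coupling partner still there.

The runs are simulated for an exercise, noise included.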